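## Analysis of the target

The target consists of two six-membered carbocycles joined through a single sp3 carbon, C7, which also carries a 2-methylpropyl chain and a hydrogen; no ring is fused to another. C7 is the only stereocentre and has the (S) configuration, with the priority order ring B > ring A > CH2 > H. Ring A (C1–C6, C1 on C7) is a fully substituted phloroglucinol with hydroxyls on C2, C4 and C6, a 3-phenylpropanoyl group on C3 and a methyl group on C5. Ring B (C1′–C6′, C1′ on C7) is the enol of a cyclohexane-1,3,5-trione with oxygen on C2′, C4′ and C6′ and gem-dimethyl groups on C3′ and C5′, that is, a syncarpic acid unit. The sensitive groups are the air-sensitive triphenol, the acidic β-triketone enol and the two C7–ring bonds, either of which can heterolyse under acid or base (reverse Friedel–Crafts or reverse Michael) and so scramble C7; strong acid can also condense a ring A hydroxyl with the ring B enol to a pyran. The synthesis is hard because C7 lies between four oxygen-bearing ortho positions, so every bond to it is hindered, because its configuration depends on telling apart two rings that look alike near C7, and because six oxygens of similar acidity must be differentiated. The strategy rests on ring B: its oxygens sit on alternate carbons (C2′, C4′, C6′) and its only extra carbons are the four methyl groups on C3′ and C5′. Without these methyl groups ring B is the 2,4,6-trihydroxyphenyl ring of a diarylmethine, so it can be carried as an arene and turned into the trione at the end by four C-methylations.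

## Retrosynthetic reasoning

**20 ⇒ 19 (three O–CH2OCH3 bonds).** The ring A phenols are masked as methoxymethyl ethers in 19. These acetals survive strong base and hydrogenolysis and come off under mild acid. The forward step must free the phenols without cyclodehydration and without heterolysis at C7.

**19 ⇒ 14 + 15 (four C–CH3 bonds at C3′ and C5′).** Cutting all four methyl groups turns the non-aromatic ring B into an aromatic trihydroxyphenyl ring and traces its extra carbons to four molecules of iodomethane 15. No bond to C7 is touched, so the stereocentre is a spectator. The forward reaction has to methylate on carbon and not oxygen, on ring B and not ring A, and stop after the fourth methyl. Ring A is therefore fully capped in 14 and ring B fully free.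

**14 ⇒ 13 ⇒ 12 ⇒ 11 (O–benzyl and O–MOM bonds).** Ring B free beside ring A capped is reached from the tris-benzyl ether 13 by hydrogenolysis. The bond-forming step before it needs one free hydroxyl on each ring, so the third benzyl group (12) and the third MOM group (13) are added after it. Ring B is benzylated first, because its phenol is unhindered while the ring A phenol is chelated to the ketone. The C7 descriptor stays R along this series.

**11 ⇒ 8 + 9 via 10 (C7–C1′ bond).** This is the only bond to C7 that can form by attack of an unhindered arene C–H on a planar, electrophilic C7. A cross-coupling or a boron-to-carbon shift would have to join two carbons that each sit between two ortho oxygens. Ring A is chosen as the electrophile (ortho-quinone methide 10, from carbinol 8) because it has no free ring position and cannot self-condense; a quinone methide on ring B would attack its own free ring carbons. Phenol 9 keeps one hydroxyl so that a chiral Brønsted acid can hold both partners, and C7 is set in this step.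

**8 ⇒ 6 + 7 (C7–CH2 bond).** The side chain comes from Grignard reagent 7 and aldehyde 6. A racemic carbinol is enough, because C7 becomes planar in 10.

**6 ⇒ 5 ⇒ 3 ⇒ 1 + 2 (ring A substituents).** The acyl and formyl groups are introduced by two electrophilic substitutions on triol 1, whose two free positions are equivalent. In 5 one hydroxyl lies between both carbonyl groups and is the least reactive, so the other two can be capped selectively to give 6. The free hydroxyl is then the one ortho to C7 that is needed for 10.

## Alternatives that were turned down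

**Alternative 1:** Ring A is dismantled instead of ring B.
- Disconnection and key step: a Danheiser benzannulation joins the cyclobutenone methyl (3R)-3-(2-ethoxy-4-oxocyclobut-2-en-1-yl)-5-methylhexanoate A2, which already carries C7, with the ynol ether tri(propan-2-yl)(prop-1-yn-1-yloxy)silane A3. On heating, A2 opens electrocyclically, adds A3 in a [2+2] sense, opens again and closes by 6π-electrocyclisation. The product is methyl (3R)-3-[6-ethoxy-2-hydroxy-3-methyl-4-(triisopropylsiloxy)phenyl]-5-methylhexanoate A1.
- For: the substitution pattern is fixed by the polarity of the two partners, and the three ring A oxygens arrive differentiated. C7 is set earlier on an open-chain ester and is not involved in the thermal cascade. On the certainty of the C7 configuration this route is stronger than the chosen one.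
- Against: A1 contains neither the acyl group nor any ring B carbon beyond the CH2CO2CH3 arm. Ring B would still have to be grown by two acylation-type C–C bond formations, the free ring position acylated, and an aryl ethyl ether cleaved under conditions that threaten the triketone and C7.
- Comparison: many steps follow the key step. The chosen route builds all of ring B in two operations (arylation, methylation) and uses only acetal and benzyl protection.

**Alternative 2:** C7 is built by a three-component conjunctive coupling.
- Disconnection and key step: the C7–ring A bond and the CH2–C(sp2) bond are cut. [2,4,6-Tris(methoxymethoxy)-3-methylphenyl]lithium A5 adds to boron of 2-ethenyl-4,4,5,5-tetramethyl-1,3,2-dioxaborolane A6. Under asymmetric palladium catalysis with prop-1-en-2-yl trifluoromethanesulfonate A7 the aryl group shifts from boron to carbon. The product is 4,4,5,5-tetramethyl-2-[(1S)-3-methyl-1-[2,4,6-tris(methoxymethoxy)-3-methylphenyl]but-3-en-1-yl]-1,3,2-dioxaborolane A4.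
- For: one catalytic step gives C7 with ring A, the side-chain precursor and a boron handle. On catalytic control of C7 it is stronger than the chosen route, whose stereo-determining step is less well precedented.
- Against: A4 is only half-way. Boron must be replaced by C1′ of a 2,4,6-trioxygenated ring with retention of stereochemical information. Electrophile-triggered arylation of aryl boronate complexes needs donors meta to boron, and here they are ortho and para. Metal-mediated coupling must join two doubly ortho-flanked carbons. Oxidation to the alcohol followed by Friedel–Crafts arylation would pass through a planar cation. Alkene hydrogenation and a late acylation of ring A by lithiation would follow.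
- Comparison: the chosen route forms the hard C7–C1′ bond by the sterically matched arene addition and sets C7 in that same step.

**Alternative 3:** Ring B is made by strain-release ring expansion.
- Disconnection and key step: two ring B bonds are cut. The enolate of (4R)-5,7-bis(benzyloxy)-6-methyl-4-(2-methylpropyl)-3,4-dihydro-2H-1-benzopyran-2-one A10 adds to a carbonyl of 2,2,4,4-tetramethylcyclobutane-1,3-dione A9. The four-membered ring opens and the new carbanion closes onto the lactone carbonyl, releasing the ring A phenol. The product is 2-[(1S)-1-[2,4-bis(benzyloxy)-6-hydroxy-3-methylphenyl]-3-methylbutyl]-3-hydroxy-4,4,6,6-tetramethylcyclohex-2-ene-1,5-dione A8.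
- For: four ring carbons and all four methyl groups come preassembled from A9, so no question of C- versus O-methylation or over-methylation arises. On that point it is stronger than the chosen key step. C7 is fixed earlier in the lactone.
- Against: the enolate of an aryl lactone can expel its own aryloxy group on warming. The nucleophile is β-branched and the electrophile is a hindered ketone between quaternary carbons, so the first addition is slow and reversible. The cascade as a whole is untested, and ring A would still need acylation next to an acid-sensitive C7.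
- Comparison: the chosen key step relies on a long-known transformation of close relatives instead of a new cascade.

Key step: step 9

Assumption: the sense of induction of the phosphoric acid in step 5 cannot be predicted for this substrate; 3,3′-bis(2,4,6-triisopropylphenyl)-1,1′-binaphthyl-2,2′-diyl hydrogen phosphate is to be used as the enantiomer that proves to lead to the drawn configuration.

## Route

Step 1
Reactants: 1 2,4,6-trihydroxytoluene; 2 3-phenylpropanoyl chloride
Product: 3 1-(2,4,6-trihydroxy-3-methylphenyl)-3-phenylpropan-1-one
Conditions: AlCl3 (3.5 equiv), PhNO2, rt → 60 °C; then 1 M HCl(aq)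
Reagents that add atoms: none
Why: Friedel–Crafts acylation of a highly activated arene whose two free positions are equivalent; the first acyl group deactivates the ring toward a second acylation. The acylium ion should be intercepted by the far more nucleophilic triol before it can cyclise onto its own phenyl ring.

Step 2
Reactants: 3 1-(2,4,6-trihydroxy-3-methylphenyl)-3-phenylpropan-1-one
Product: 5 2,4,6-trihydroxy-3-methyl-5-(3-phenylpropanoyl)benzaldehyde, via aryl iminium chloride 4 (not isolated)
Conditions: POCl3 (1.5 equiv), DMF (3 equiv), EtOAc, 0 °C → rt; then H2O, 50 °C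
Reagents that add atoms: N,N-dimethylformamide, CN(C)C=O; water, O
Why: Vilsmeier–Haack formylation; the only remaining ring C–H, still activated by three hydroxyls, attacks the chloroiminium ion to give 4, which is hydrolysed to the aldehyde on work-up.

Step 3
Reactants: 5 2,4,6-trihydroxy-3-methyl-5-(3-phenylpropanoyl)benzaldehyde
Product: 6 2-hydroxy-4,6-bis(methoxymethoxy)-5-methyl-3-(3-phenylpropanoyl)benzaldehyde
Conditions: MOMCl (2.2 equiv), i-Pr2NEt (3 equiv), CH2Cl2, 0 °C → rt
Reagents that add atoms: chloromethyl methyl ether (two equivalents of MOMCl), COCCl.COCCl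
Why: MOM protection of phenols with a hindered amine base; two molecules of the chloride are taken up. The hydroxyl between the formyl and the acyl group is hydrogen-bonded to both carbonyls and flanked on both sides, so its anion is the least nucleophilic and the other two oxygens should be capped first.

Step 4
Reactants: 6 2-hydroxy-4,6-bis(methoxymethoxy)-5-methyl-3-(3-phenylpropanoyl)benzaldehyde; 7 isobutylmagnesium bromide
Product: 8 rac-1-[2-hydroxy-3-(1-hydroxy-3-methylbutyl)-4,6-bis(methoxymethoxy)-5-methylphenyl]-3-phenylpropan-1-one
Conditions: i-BuMgBr (2.3 equiv), THF, −78 → −20 °C; NH4Cl(aq)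
Reagents that add atoms: none
Why: Grignard addition to an aldehyde: one equivalent of 7 is spent on the phenol and the next adds to the formyl group, which is far more electrophilic and less hindered than the di-ortho-substituted, enolisable aryl ketone. The carbinol centre forms without control, which does not matter because it becomes planar in step 5. Compound 8 is an acid-sensitive ortho-hydroxybenzyl alcohol and is carried on without chromatography.

Step 5
Reactants: 8 rac-1-[2-hydroxy-3-(1-hydroxy-3-methylbutyl)-4,6-bis(methoxymethoxy)-5-methylphenyl]-3-phenylpropan-1-one; 9 3,5-bis(benzyloxy)phenol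
Product: 11 1-[3-[(1R)-1-[2,4-bis(benzyloxy)-6-hydroxyphenyl]-3-methylbutyl]-2-hydroxy-4,6-bis(methoxymethoxy)-5-methylphenyl]-3-phenylpropan-1-one, via ortho-quinone methide 10 (not isolated)
Conditions: 3,3′-bis(2,4,6-triisopropylphenyl)-1,1′-binaphthyl-2,2′-diyl hydrogen phosphate (10 mol %, the enantiomer that furnishes 11), 9 (2 equiv), 5 Å MS, toluene, −20 → 0 °C
Reagents that add atoms: none
Why: Chiral-phosphoric-acid-catalysed Friedel–Crafts arylation of an ortho-quinone methide: the acid dehydrates 8 to 10 and binds both partners by hydrogen bonds (P–OH to the quinone methide oxygen, P=O to the phenolic OH of 9), so that the carbon ortho to that OH attacks one face of C7 and the catalyst sets the C7 configuration. Ring A has no free ring position, so 10 cannot self-condense, and the excess of 9 keeps double alkylation down. Low temperature limits acid-induced reversal of the addition, which would erode the configuration.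

Step 6
Reactants: 11 1-[3-[(1R)-1-[2,4-bis(benzyloxy)-6-hydroxyphenyl]-3-methylbutyl]-2-hydroxy-4,6-bis(methoxymethoxy)-5-methylphenyl]-3-phenylpropan-1-one
Product: 12 1-[2-hydroxy-4,6-bis(methoxymethoxy)-5-methyl-3-[(1R)-3-methyl-1-[2,4,6-tris(benzyloxy)phenyl]butyl]phenyl]-3-phenylpropan-1-one
Conditions: BnBr (1.05 equiv), K2CO3 (1.5 equiv), acetone, rt
Reagents that add atoms: benzyl bromide, BrCc1ccccc1
Why: Williamson ether synthesis: the ring B phenoxide is benzylated, whereas the ring A hydroxyl, chelated to the ketone and wedged between the acyl group and C7, should not react with one equivalent of bromide at room temperature. Any isomer of 11 formed by attack para to the hydroxyl of 9 gives the same tris-benzyl ether, so both converge on 12. C7 is untouched; its descriptor stays R.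

Step 7
Reactants: 12 1-[2-hydroxy-4,6-bis(methoxymethoxy)-5-methyl-3-[(1R)-3-methyl-1-[2,4,6-tris(benzyloxy)phenyl]butyl]phenyl]-3-phenylpropan-1-one
Product: 13 1-[2,4,6-tris(methoxymethoxy)-3-methyl-5-[(1R)-3-methyl-1-[2,4,6-tris(benzyloxy)phenyl]butyl]phenyl]-3-phenylpropan-1-one
Conditions: NaH (1.2 equiv), MOMCl (1.5 equiv), THF–DMF, 0 °C → rt
Reagents that add atoms: chloromethyl methyl ether (MOMCl), COCCl
Why: MOM protection of the last, chelated phenol through its sodium salt; the ethers and C7 are inert to NaH at low temperature, and only a slight excess of base is used so that the ketone is not enolised. The descriptor stays R.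

Step 8
Reactants: 13 1-[2,4,6-tris(methoxymethoxy)-3-methyl-5-[(1R)-3-methyl-1-[2,4,6-tris(benzyloxy)phenyl]butyl]phenyl]-3-phenylpropan-1-one
Product: 14 1-[2,4,6-tris(methoxymethoxy)-3-methyl-5-[(1R)-3-methyl-1-(2,4,6-trihydroxyphenyl)butyl]phenyl]-3-phenylpropan-1-one
Conditions: H2 (1 atm), 10% Pd/C, EtOAc–EtOH, rt
Reagents that add atoms: none
Why: Hydrogenolysis of three aryl benzyl ethers over Pd/C; MOM ethers, the hindered aryl ketone and the C7–aryl bonds, which carry no heteroatom on C7, should be stable at 1 atm and room temperature.

Step 9
Reactants: 14 1-[2,4,6-tris(methoxymethoxy)-3-methyl-5-[(1R)-3-methyl-1-(2,4,6-trihydroxyphenyl)butyl]phenyl]-3-phenylpropan-1-one; 15 iodomethane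
Product: 19 3-hydroxy-4,4,6,6-tetramethyl-2-[(1S)-3-methyl-1-[2,4,6-tris(methoxymethoxy)-3-methyl-5-(3-phenylpropanoyl)phenyl]butyl]cyclohex-2-ene-1,5-dione, via monomethyl arene 16 (not isolated), via dimethyl arene 17 (not isolated), via trimethyl dienone 18 (not isolated)
Conditions: NaOMe (6 equiv), 15 (4.4 equiv), MeOH, 0 °C → rt, Ar; then NaH2PO4(aq) to pH 4–5
Reagents that add atoms: iodomethane (three further equivalents of 15), CI.CI.CI
Why: Sodium methoxide turns the trihydroxyphenyl ring of 14 into its polyanion, an ambident nucleophile that in methanol attacks the soft electrophile 15 through carbon by SN2 substitution, because the oxygens are tied up by hydrogen bonding and sodium coordination. Four molecules of 15 are consumed, one for each new C–CH3 bond: the first two methyl groups enter at C3′ and C5′ with rearomatisation (16, 17); the third and fourth go to the same two carbons, create the quaternary centres and break aromaticity for good (18), leaving ring B as the sodium enolate of 19. The closest known reactions are the exhaustive C-methylation of phloroglucinol and of 2-acylphloroglucinols with iodomethane and sodium methoxide, the standard laboratory entry to syncarpic acid derivatives. No ring closes and no stereocentre is formed; C7 has no acidic hydrogen under these conditions because the adjacent ring is already anionic, and no fragmentation path is open because ring A has no free phenol, so the configuration from step 5 is carried through (the descriptor becomes S only through the priority rules). Three selectivities are needed: ring B over ring A, secured by the three MOM ethers, the absence of any ring hydrogen on ring A and the negligible enolisation of the hindered aryl ketone by methoxide in methanol; carbon over oxygen, secured by the protic medium; and C3′ and C5′ over C1′, secured by the bulk of the branched substituent on C1′. After four methylations the remaining anion is a vinylogous carboxylate, far less nucleophilic than the phenoxides before it, so with a small excess of 15 at 0–25 °C a fifth methylation at C1′ or on the enol oxygen should stay minor. The reaction is run under argon and acidified only to pH 4–5 to spare the MOM ethers.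

Step 10
Reactants: 19 3-hydroxy-4,4,6,6-tetramethyl-2-[(1S)-3-methyl-1-[2,4,6-tris(methoxymethoxy)-3-methyl-5-(3-phenylpropanoyl)phenyl]butyl]cyclohex-2-ene-1,5-dione
Product: 20 3-hydroxy-4,4,6,6-tetramethyl-2-[(1S)-3-methyl-1-[2,4,6-trihydroxy-3-methyl-5-(3-phenylpropanoyl)phenyl]butyl]cyclohex-2-ene-1,5-dione
Conditions: HCl (1.25 M in MeOH), 0 °C → rt
Reagents that add atoms: none
Why: Acid-catalysed acetal exchange removes the three MOM ethers; the two next to the ketone are assisted by chelation. The temperature is kept at or below ambient and the reaction stopped at full conversion, so that neither cyclodehydration between a ring A phenol and the ring B enol nor acid-induced heterolysis at C7 sets in.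

## Compound list

1 | 2,4,6-trihydroxytoluene | Cc1c(O)cc(O)cc1O | starting material
2 | 3-phenylpropanoyl chloride | O=C(Cl)CCc1ccccc1 | starting material
3 | 1-(2,4,6-trihydroxy-3-methylphenyl)-3-phenylpropan-1-one | Cc1c(O)cc(O)c(C(=O)CCc2ccccc2)c1O | intermediate
4 | N-methyl-N-{[2,4,6-trihydroxy-3-methyl-5-(3-phenylpropanoyl)phenyl]methylidene}methanaminium chloride | C[N+](C)=Cc1c(O)c(C)c(O)c(C(=O)CCc2ccccc2)c1O.[Cl-] | intermediate
5 | 2,4,6-trihydroxy-3-methyl-5-(3-phenylpropanoyl)benzaldehyde | Cc1c(O)c(C=O)c(O)c(C(=O)CCc2ccccc2)c1O | intermediate
6 | 2-hydroxy-4,6-bis(methoxymethoxy)-5-methyl-3-(3-phenylpropanoyl)benzaldehyde | Cc1c(OCOC)c(C=O)c(O)c(C(=O)CCc2ccccc2)c1OCOC | intermediate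
7 | isobutylmagnesium bromide | CC(C)C[Mg]Br | starting material
8 | rac-1-[2-hydroxy-3-(1-hydroxy-3-methylbutyl)-4,6-bis(methoxymethoxy)-5-methylphenyl]-3-phenylpropan-1-one (racemic, no configuration assigned) | Cc1c(OCOC)c(C(O)CC(C)C)c(O)c(C(=O)CCc2ccccc2)c1OCOC | intermediate
9 | 3,5-bis(benzyloxy)phenol | Oc1cc(OCc2ccccc2)cc(OCc2ccccc2)c1 | starting material
10 | (6Z)-3,5-bis(methoxymethoxy)-4-methyl-6-(3-methylbutylidene)-2-(3-phenylpropanoyl)cyclohexa-2,4-dien-1-one (Z expected, side chain syn to the ring carbonyl) | CC(C)C/C=C1\C(=O)C(C(=O)CCc2ccccc2)=C(OCOC)C(C)=C1OCOC | intermediate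
11 | 1-[3-[(1R)-1-[2,4-bis(benzyloxy)-6-hydroxyphenyl]-3-methylbutyl]-2-hydroxy-4,6-bis(methoxymethoxy)-5-methylphenyl]-3-phenylpropan-1-one | Cc1c(OCOC)c(C(=O)CCc2ccccc2)c(O)c([C@H](CC(C)C)c2c(O)cc(OCc3ccccc3)cc2OCc2ccccc2)c1OCOC | intermediate
12 | 1-[2-hydroxy-4,6-bis(methoxymethoxy)-5-methyl-3-[(1R)-3-methyl-1-[2,4,6-tris(benzyloxy)phenyl]butyl]phenyl]-3-phenylpropan-1-one | Cc1c(OCOC)c(C(=O)CCc2ccccc2)c(O)c([C@H](CC(C)C)c2c(OCc3ccccc3)cc(OCc3ccccc3)cc2OCc2ccccc2)c1OCOC | intermediate
13 | 1-[2,4,6-tris(methoxymethoxy)-3-methyl-5-[(1R)-3-methyl-1-[2,4,6-tris(benzyloxy)phenyl]butyl]phenyl]-3-phenylpropan-1-one | Cc1c(OCOC)c(C(=O)CCc2ccccc2)c(OCOC)c([C@H](CC(C)C)c2c(OCc3ccccc3)cc(OCc3ccccc3)cc2OCc2ccccc2)c1OCOC | intermediate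
14 | 1-[2,4,6-tris(methoxymethoxy)-3-methyl-5-[(1R)-3-methyl-1-(2,4,6-trihydroxyphenyl)butyl]phenyl]-3-phenylpropan-1-one | Cc1c(OCOC)c(C(=O)CCc2ccccc2)c(OCOC)c([C@H](CC(C)C)c2c(O)cc(O)cc2O)c1OCOC | intermediate
15 | iodomethane | CI | starting material
16 | 1-[2,4,6-tris(methoxymethoxy)-3-methyl-5-[(1R)-3-methyl-1-(2,4,6-trihydroxy-3-methylphenyl)butyl]phenyl]-3-phenylpropan-1-one | Cc1c(OCOC)c(C(=O)CCc2ccccc2)c(OCOC)c([C@H](CC(C)C)c2c(O)cc(O)c(C)c2O)c1OCOC | intermediate
17 | 1-[5-[(1R)-1-(2,4,6-trihydroxy-3,5-dimethylphenyl)-3-methylbutyl]-2,4,6-tris(methoxymethoxy)-3-methylphenyl]-3-phenylpropan-1-one | Cc1c(OCOC)c(C(=O)CCc2ccccc2)c(OCOC)c([C@H](CC(C)C)c2c(O)c(C)c(O)c(C)c2O)c1OCOC | intermediate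
18 | 3,5-dihydroxy-4,6,6-trimethyl-2-[(1S)-3-methyl-1-[2,4,6-tris(methoxymethoxy)-3-methyl-5-(3-phenylpropanoyl)phenyl]butyl]cyclohexa-2,4-dien-1-one | Cc1c(OCOC)c(C(=O)CCc2ccccc2)c(OCOC)c([C@H](CC(C)C)C2=C(O)C(C)=C(O)C(C)(C)C2=O)c1OCOC | intermediate
19 | 3-hydroxy-4,4,6,6-tetramethyl-2-[(1S)-3-methyl-1-[2,4,6-tris(methoxymethoxy)-3-methyl-5-(3-phenylpropanoyl)phenyl]butyl]cyclohex-2-ene-1,5-dione | Cc1c(OCOC)c(C(=O)CCc2ccccc2)c(OCOC)c([C@H](CC(C)C)C2=C(O)C(C)(C)C(=O)C(C)(C)C2=O)c1OCOC | intermediate
20 | 3-hydroxy-4,4,6,6-tetramethyl-2-[(1S)-3-methyl-1-[2,4,6-trihydroxy-3-methyl-5-(3-phenylpropanoyl)phenyl]butyl]cyclohex-2-ene-1,5-dione | Cc1c(O)c(C(=O)CCc2ccccc2)c(O)c([C@H](CC(C)C)C2=C(O)C(C)(C)C(=O)C(C)(C)C2=O)c1O | target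

## Step count and least certain steps

Total: 10 steps. Longest linear sequence: 10 steps (1 → 20); compounds 2, 7, 9 and 15 are bought.

**Step 9 (key step).** Methylation may not stop cleanly at four. A fifth methyl can enter at C1′ or on the enol oxygen once excess iodide is present, the sequence can stall at the stage of 17 or 18, or an oxygen can be methylated at an intermediate stage. The successive anions differ only gradually in nucleophilicity, and the polyanion is also prone to oxidation by air. Fallback: bring in the four methyl groups preformed. Carbinol 8 is treated with commercial syncarpic acid (2,2,4,4-tetramethylcyclohexane-1,3,5-trione) under the acid catalysis of step 5, with the catalyst of the sense that gives the (S) adduct. Conjugate addition of the cyclic trione to quinone methide 10, a known reaction type for cyclic 1,3-diketones, should give 3-hydroxy-2-[(1S)-1-[2-hydroxy-4,6-bis(methoxymethoxy)-5-methyl-3-(3-phenylpropanoyl)phenyl]-3-methylbutyl]-4,4,6,6-tetramethylcyclohex-2-ene-1,5-dione F1. Its two MOM ethers are removed as in step 10. The fallback sets out from 8 and comes back at 20.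

**Step 5.** Facial selectivity in the attack on 10 may be poor, because the substrate offers the acid several hydrogen-bond acceptors. Part of the attack may go para to the hydroxyl of 9 with a different sense, and acid-mediated reversal can erode the enantiomer ratio. Fallback: classical resolution. Scalemic 11 is acylated on its ring B hydroxyl with (1S)-(−)-camphanic chloride (Et3N, DMAP, CH2Cl2). This gives 3,5-bis(benzyloxy)-2-[(1R)-1-[2-hydroxy-4,6-bis(methoxymethoxy)-5-methyl-3-(3-phenylpropanoyl)phenyl]-3-methylbutyl]phenyl (1S,4R)-4,7,7-trimethyl-3-oxo-2-oxabicyclo[2.2.1]heptane-1-carboxylate F2 together with its diastereomer 3,5-bis(benzyloxy)-2-[(1S)-1-[2-hydroxy-4,6-bis(methoxymethoxy)-5-methyl-3-(3-phenylpropanoyl)phenyl]-3-methylbutyl]phenyl (1S,4R)-4,7,7-trimethyl-3-oxo-2-oxabicyclo[2.2.1]heptane-1-carboxylate F3. The two are separated by crystallisation or chromatography, and F2 is cleaved with K2CO3 in methanol. The fallback sets out from 11 and comes back at 11.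

**Step 3.** Site selectivity may be lost: protection can run on to the tris-acetal or cap the wrong pair of hydroxyls, since all three are hydrogen-bonded to a carbonyl and differ only in degree. Fallback: protect everything and remove one group. Triol 5 is converted with NaH and excess MOMCl into 2,4,6-tris(methoxymethoxy)-3-methyl-5-(3-phenylpropanoyl)benzaldehyde F4. MgBr2·OEt2, which binds between the two carbonyl groups, then removes the acetal lying between them. The fallback sets out from 5 and comes back at 6.

**Step 4.** The aldehyde may be reduced by β-hydride transfer from 7, or the reagent may attack or enolise the ketone. Premature loss of water from 8 on work-up, followed by dimerisation of 10, is also possible; 8 is both hindered and labile. Fallback: aldehyde 6 is olefinated with the ylide from (2-methylpropyl)triphenylphosphonium bromide (KHMDS, 2.2 equiv, THF) to give 1-[2-hydroxy-4,6-bis(methoxymethoxy)-5-methyl-3-(3-methylbut-1-en-1-yl)phenyl]-3-phenylpropan-1-one F5 as an E/Z mixture. Under the conditions of step 5 the acid protonates the alkene carbon remote from the ring and generates the same quinone methide 10. The fallback sets out from 6 and comes back at 11.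

**Step 6.** The ring A hydroxyl may be benzylated as well, or ring B may be benzylated on carbon, if the reactivity difference between the two phenols is smaller than expected. Fallback: avoid the selective step. Carbinol 8 is coupled under the conditions of step 5 (catalyst enantiomer chosen for 12) with commercial 1,3,5-tris(benzyloxy)benzene in place of 9, which gives 12 directly, at the price of losing the hydrogen bond from the nucleophile to the catalyst. The fallback sets out from 8, comes back at 12 and makes no new compound.

## Further compounds

F1 | step 9 | 3-hydroxy-2-[(1S)-1-[2-hydroxy-4,6-bis(methoxymethoxy)-5-methyl-3-(3-phenylpropanoyl)phenyl]-3-methylbutyl]-4,4,6,6-tetramethylcyclohex-2-ene-1,5-dione | Cc1c(OCOC)c(C(=O)CCc2ccccc2)c(O)c([C@H](CC(C)C)C2=C(O)C(C)(C)C(=O)C(C)(C)C2=O)c1OCOC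
F2 | step 5 | 3,5-bis(benzyloxy)-2-[(1R)-1-[2-hydroxy-4,6-bis(methoxymethoxy)-5-methyl-3-(3-phenylpropanoyl)phenyl]-3-methylbutyl]phenyl (1S,4R)-4,7,7-trimethyl-3-oxo-2-oxabicyclo[2.2.1]heptane-1-carboxylate | Cc1c(OCOC)c(C(=O)CCc2ccccc2)c(O)c([C@H](CC(C)C)c2c(OC(=O)[C@@]34CC[C@@](C)(C(=O)O3)C4(C)C)cc(OCc3ccccc3)cc2OCc2ccccc2)c1OCOC
F3 | step 5 | 3,5-bis(benzyloxy)-2-[(1S)-1-[2-hydroxy-4,6-bis(methoxymethoxy)-5-methyl-3-(3-phenylpropanoyl)phenyl]-3-methylbutyl]phenyl (1S,4R)-4,7,7-trimethyl-3-oxo-2-oxabicyclo[2.2.1]heptane-1-carboxylate | Cc1c(OCOC)c(C(=O)CCc2ccccc2)c(O)c([C@@H](CC(C)C)c2c(OC(=O)[C@@]34CC[C@@](C)(C(=O)O3)C4(C)C)cc(OCc3ccccc3)cc2OCc2ccccc2)c1OCOC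
F4 | step 3 | 2,4,6-tris(methoxymethoxy)-3-methyl-5-(3-phenylpropanoyl)benzaldehyde | Cc1c(OCOC)c(C=O)c(OCOC)c(C(=O)CCc2ccccc2)c1OCOC
F5 | step 4 | 1-[2-hydroxy-4,6-bis(methoxymethoxy)-5-methyl-3-(3-methylbut-1-en-1-yl)phenyl]-3-phenylpropan-1-one (E/Z mixture) | Cc1c(OCOC)c(C=CC(C)C)c(O)c(C(=O)CCc2ccccc2)c1OCOC
F0 | step 6 | none | none
A1 | alternative 1 | methyl (3R)-3-[6-ethoxy-2-hydroxy-3-methyl-4-(triisopropylsiloxy)phenyl]-5-methylhexanoate | Cc1c(O[Si](C(C)C)(C(C)C)C(C)C)cc(OCC)c([C@H](CC(C)C)CC(=O)OC)c1O
A2 | alternative 1 | methyl (3R)-3-(2-ethoxy-4-oxocyclobut-2-en-1-yl)-5-methylhexanoate (ring carbon unassigned) | CCOC1=CC(=O)C1[C@H](CC(C)C)CC(=O)OC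
A3 | alternative 1 | tri(propan-2-yl)(prop-1-yn-1-yloxy)silane | CC#CO[Si](C(C)C)(C(C)C)C(C)C
A4 | alternative 2 | 4,4,5,5-tetramethyl-2-[(1S)-3-methyl-1-[2,4,6-tris(methoxymethoxy)-3-methylphenyl]but-3-en-1-yl]-1,3,2-dioxaborolane | Cc1c(OCOC)cc(OCOC)c([C@H](CC(C)=C)B2OC(C)(C)C(C)(C)O2)c1OCOC
A5 | alternative 2 | [2,4,6-tris(methoxymethoxy)-3-methylphenyl]lithium | [Li]c1c(OCOC)cc(OCOC)c(C)c1OCOC
A6 | alternative 2 | 2-ethenyl-4,4,5,5-tetramethyl-1,3,2-dioxaborolane | C=CB1OC(C)(C)C(C)(C)O1
A7 | alternative 2 | prop-1-en-2-yl trifluoromethanesulfonate | CC(=C)OS(=O)(=O)C(F)(F)F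
A8 | alternative 3 | 2-[(1S)-1-[2,4-bis(benzyloxy)-6-hydroxy-3-methylphenyl]-3-methylbutyl]-3-hydroxy-4,4,6,6-tetramethylcyclohex-2-ene-1,5-dione | Cc1c(OCc2ccccc2)cc(O)c([C@H](CC(C)C)C2=C(O)C(C)(C)C(=O)C(C)(C)C2=O)c1OCc1ccccc1
A9 | alternative 3 | 2,2,4,4-tetramethylcyclobutane-1,3-dione | CC1(C)C(=O)C(C)(C)C1=O
A10 | alternative 3 | (4R)-5,7-bis(benzyloxy)-6-methyl-4-(2-methylpropyl)-3,4-dihydro-2H-1-benzopyran-2-one | Cc1c(OCc2ccccc2)cc2OC(=O)C[C@@H](CC(C)C)c2c1OCc1ccccc1
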